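Two questions stood over this flask, and these were the runs I had to answer them from.

| flask | J | Q | remark | time |
|---|---|---|---|---|
| epsilon | 2.8 M | 2 M | run made earlier |  |
| delta | 2 M | 1 M | run made earlier |  |
| flask | 2.0 M | 2.00 M |  | 3.0 h |

- epsilon (time / h: E / %, G / %): 0.333: 13.1, 0.4; 0.667: 33.6, 9.6; 1.00: 54.0, 29.8; 1.33: 64.3, 41.4; 1.50: 67.6, 42.7; 2.00: 70.0, 46.0; 2.50: 70.6, 47.2
- delta (time / h: E / %, G / %): 0.200: 9.1, 0.1; 0.333: 19.6, 0; 0.667: 38.3, 4.4; 1.33: 47.0, 14.6; 2.50: 50.4, 16.6

(scatter of a reading: 0.5 percentage points)

- what is said of E includes G
- J, G, Q is a solid; its amount is given per volume of the solution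
- at the start none of J is in solution
- at the start none of Q is in solution
- L means what is dissolved; the solid is not counted in it
- L is what J becomes in solution

- E and G together at 3.0 h, in percent of the J charged
- concentration of L in solution at 3.0 h, in percent of saturation

- I followed one J through the runs: once dissolved as L, it had to meet a Q to end as E, counted with G. The last E reading in the epsilon run came to 1.98 M against 2 M of Q, and in the delta run to 1.01 M against 1 M, so I read one Q used per E, with Q the limiting reagent in both.
- For this flask I reckoned 100% as the partner share, the smaller of [Q] and [J] charged over [J] charged, which, at one Q used per E, is the chance that a J finds a Q given enough time. That share was the level the curve could run into.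
- After a slow start, E in the epsilon run climbed at 1.72 M h⁻¹ between 0.667 h and 1.00 h, and I took that reading as my estimate of the slope in this flask.
- Drawn from zero time, that straight line met the level at an estimated knee near 1.17 h, before the asked 3.0 h. Beyond the knee I expected a slow creep, because the charges were equal and neither partner stayed in excess. My own value therefore lay below 100%, without a figure.
- The forecast gave 95.5% and 16% of saturation, saying: “The flask is stoichiometric, so neither reagent stays in excess.”

- The flask gave 93.7% at 3.0 h, with [L] at 12.7% of saturation. Dissolved L then stood at 6.26% of the J charged, and the partner share of 100% less the result is 6.3 percentage points.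

    J ⇌ L, rate k1*(cs1 - [L]) while solid is left; crystals form when [L] > cs1 (solubility = 0.990 M, k = 0.00869 s⁻¹)
    L + Z → E (k = 8.63 × 10⁻⁴ L mol⁻¹ s⁻¹)
    G ⇌ E, rate k3*(cs3 - [E]) while solid is left; crystals form when [E] > cs3 (solubility = 0.670 M, k = 0.0174 s⁻¹)
    Q ⇌ Z, rate k4*(cs4 - [Z]) while solid is left; crystals form when [Z] > cs4 (solubility = 0.930 M, k = 0.00147 s⁻¹)
- In the neighbour flask with 0.80 M of Q, the partner share is 40.0%. That flask gave 40.0% at 3.00 h, with 0.016% of its Q left.

The data are simulated with constants of no real substance; noise was put on by code.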